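**Strategy.** With daucane numbering (C1 quaternary CMe, C4 carbinol, C5 fusion CH, C6 acyloxy carbon, C9 ketone), the 1,4-dioxygenated C6–C7–C8–C9 segment of the seven-membered ring is the retron of a de Mayo reaction. Irradiation of a 2-substituted 3-benzyloxycyclopent-2-enone carrying the C4 carbinol and a methallyl terminus forms C5–C1 and C9–C10 in one intramolecular [2+2] step, closing the cyclopentane and fixing the C1 quaternary centre from C4; hydrogenolytic retro-aldol scission of C5–C9 then expands the cyclopentanedione into the cycloheptane-1,4-dione of the trans-hydroazulene. The precursor is a monocyclic vinylogous ester made from (S)-terpinen-4-ol.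

Key step: step 8

Assumption: (S)-terpinen-4-ol (the dextrorotatory enantiomer) is taken as commercially available in enantiopure form; material of lower ee would be upgraded first. Daucane numbering as defined above is used for all atom labels, and the bicyclic compounds are named with the azulene numbering of the target.

Step 1
Reactants: 1 (S)-terpinen-4-ol
Product: 2 triethyl{[(1S)-4-methyl-1-(propan-2-yl)cyclohex-3-en-1-yl]oxy}silane
Conditions: TESOTf, 2,6-lutidine, CH2Cl2, 0 °C
Reagents that add atoms: triethylsilyl trifluoromethanesulfonate, CC[Si](CC)(CC)OS(=O)(=O)C(F)(F)F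
Why: O-silylation of the hindered tertiary alcohol with the silyl triflate masks it through the oxidative cleavage, olefination and acid chloride chemistry, the stereocentre (future C4) being untouched.

Step 2
Reactants: 2 triethyl{[(1S)-4-methyl-1-(propan-2-yl)cyclohex-3-en-1-yl]oxy}silane
Product: 4 (3S)-6-oxo-3-(propan-2-yl)-3-[(triethylsilyl)oxy]heptanoic acid, via keto aldehyde 3 (not isolated)
Conditions: O3, CH2Cl2, −78 °C; PPh3, −78 °C → rt; then NaClO2, NaH2PO4, 2-methyl-2-butene, t-BuOH/H2O, 0 °C → rt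
Reagents that add atoms: ozone, [O-][O+]=O; sodium chlorite, [Na+].[O-]Cl=O
Why: Ozonolysis of the trisubstituted ring alkene with reductive work-up gives the keto aldehyde, and the Pinnick chlorite oxidation then oxidises only the aldehyde, so the two termini are differentiated as methyl ketone (future C1) and carboxylic acid (future C6).

Step 3
Reactants: 4 (3S)-6-oxo-3-(propan-2-yl)-3-[(triethylsilyl)oxy]heptanoic acid
Product: 5 (3S)-6-methyl-3-(propan-2-yl)-3-[(triethylsilyl)oxy]hept-6-enoic acid
Conditions: Ph3PCH3Br (2.5 equiv), KOt-Bu (2.5 equiv), THF, 0 °C → rt; aqueous citric acid work-up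
Reagents that add atoms: methyltriphenylphosphonium bromide, C[P+](c1ccccc1)(c1ccccc1)c1ccccc1.[Br-]
Why: Wittig methylenation with excess ylide converts the methyl ketone into the 1,1-disubstituted alkene C1=C10, the carboxylate being inert to the ylide.

Step 4
Reactants: 5 (3S)-6-methyl-3-(propan-2-yl)-3-[(triethylsilyl)oxy]hept-6-enoic acid; 6 (3-ethoxy-3-oxopropyl)zinc bromide
Product: 8 ethyl (6S)-9-methyl-4-oxo-6-(propan-2-yl)-6-[(triethylsilyl)oxy]dec-9-enoate, via acid chloride 7 (not isolated)
Conditions: 1-chloro-N,N,2-trimethylprop-1-en-1-amine, CH2Cl2, 0 °C → rt; then 6 (0.5 M in THF), Pd(PPh3)4 (5 mol %), THF, 0 °C → rt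
Reagents that add atoms: none
Why: Neutral acid chloride formation followed by Pd-catalysed Negishi acylation with the ester-bearing alkylzinc (a zinc homoenolate) should give the γ-keto ester without ever enolising the β-silyloxy carbonyl unit.

Step 5
Reactants: 8 ethyl (6S)-9-methyl-4-oxo-6-(propan-2-yl)-6-[(triethylsilyl)oxy]dec-9-enoate
Product: 9 ethyl (6S)-6-hydroxy-9-methyl-4-oxo-6-(propan-2-yl)dec-9-enoate
Conditions: HF·pyridine, pyridine, THF, 0 °C → rt
Reagents that add atoms: none
Why: Fluoride-mediated Si–O cleavage (desilylation) frees the tertiary alcohol, which is needed as the oxyanion in step 6 and as the hydrogen-bond donor in step 8.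

Step 6
Reactants: 9 ethyl (6S)-6-hydroxy-9-methyl-4-oxo-6-(propan-2-yl)dec-9-enoate
Product: 10 2-[(3R)-3-hydroxy-2,6-dimethylhept-6-en-3-yl]cyclopentane-1,3-dione (enol form: 3-hydroxycyclopent-2-en-1-one)
Conditions: KHMDS (3.2 equiv), THF, −78 → 0 °C (inverse addition); AcOH quench, cold work-up at pH 4
Reagents that add atoms: none
Why: Intramolecular Claisen (Dieckmann-type) condensation of the γ-keto ester: with excess amide base the substrate exists as alkoxide/enolate dianions, in which the C4 oxide cannot leave (no E1cB) and retro-aldol cleavage is shut down, while reversible enolate equilibration should funnel the C5 enolate onto the ester to give the dione as its stable enolate; the descriptor changes from S to R only because the CIP priorities change.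

Step 7
Reactants: 10 2-[(3R)-3-hydroxy-2,6-dimethylhept-6-en-3-yl]cyclopentane-1,3-dione
Product: 11 3-(benzyloxy)-2-[(3R)-3-hydroxy-2,6-dimethylhept-6-en-3-yl]cyclopent-2-en-1-one
Conditions: BnBr, K2CO3, DMF, rt
Reagents that add atoms: benzyl bromide, BrCc1ccccc1
Why: O-alkylation of the vinylogous acid, since C-alkylation at the fully hindered C5 is blocked and carbonate does not deprotonate the tertiary alcohol; the dione is symmetric, so only one enol ether can form.

Step 8
Reactants: 11 3-(benzyloxy)-2-[(3R)-3-hydroxy-2,6-dimethylhept-6-en-3-yl]cyclopent-2-en-1-one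
Product: 12 (1R,5S,7R,10R)-5-(benzyloxy)-10-hydroxy-7-methyl-10-(propan-2-yl)tricyclo[5.3.0.0^{1,5}]decan-2-one
Conditions: hν (medium-pressure Hg lamp, Pyrex filter, λ > 290 nm), degassed cyclohexane/CH2Cl2 (9:1), 0.005 M, 10 °C
Reagents that add atoms: none
Why: Excitation of the vinylogous ester gives its triplet state, which adds to the pendant 1,1-disubstituted alkene through a 1,4-biradical to a cis-fused cyclobutane; the closest known reaction type is the intramolecular enone–alkene [2+2] photocycloaddition of 2-(pent-4-enyl)cyclopentane-1,3-dione enol derivatives, the first half of an intramolecular de Mayo reaction. The cyclopentane closes by 1,5-bonding (5-exo mode, rule of five) of the enone α-carbon C5 to the internal alkene carbon C1, and the cyclobutane by subsequent C9–C10 radical recombination, which gives the straight and not the crossed adduct. C1 is controlled by C4: in a non-polar solvent the tertiary OH is hydrogen-bonded to the C6 carbonyl, which holds O4 in the enone plane syn to C6, so that tether carbon C3 and the isopropyl group lie on opposite faces and the alkene can add only from the C3 face, placing the C1 methyl cis to O4. C5 and C9 follow from the obligatory cis fusion of both five-membered rings to the cyclobutane. The step needs straight regiochemistry, secured by the three-atom tether on C5, and alkene-face selectivity, secured by the hydrogen bond and by the absence of competing acceptors (an ether and not an ester on the enol oxygen, no protic solvent).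

Step 9
Reactants: 12 (1R,5S,7R,10R)-5-(benzyloxy)-10-hydroxy-7-methyl-10-(propan-2-yl)tricyclo[5.3.0.0^{1,5}]decan-2-one
Product: 14 (3R,3aR,8aR)-3-hydroxy-8a-methyl-3-(propan-2-yl)octahydroazulene-4,7-dione (trans-fused; C6 and C9 ketones), via cyclobutanol 13 (not isolated)
Conditions: H2 (1 atm), 10% Pd/C, EtOAc, rt; filter; then Et3N (cat.), CH2Cl2, rt
Reagents that add atoms: none
Why: Hydrogenolysis of the benzyl ether unveils a cyclobutanol β to the C6 ketone, which should undergo strain-driven retro-aldol cleavage of C5–C9 (de Mayo fragmentation) under neutral conditions; amine then equilibrates C5 to the trans-fused epimer, in which C6 is anti to the isopropyl group and hydrogen-bonded to the cis C4 hydroxyl.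

Step 10
Reactants: 14 (3R,3aR,8aR)-3-hydroxy-8a-methyl-3-(propan-2-yl)octahydroazulene-4,7-dione
Product: 15 (3R,3aS,4S,8aR)-3,4-dihydroxy-8a-methyl-3-(propan-2-yl)octahydroazulen-7(1H)-one
Conditions: Me4NBH(OAc)3, MeCN/AcOH (1:1), −20 °C
Reagents that add atoms: none
Why: Evans–Saksena hydroxyl-directed reduction: the borohydride bound to the C4 oxygen delivers hydride intramolecularly to the β-face of the C6 ketone only, giving the anti-1,3-diol (6α-OH, 6S) and leaving the undirected C9 ketone untouched.

Step 11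
Reactants: 15 (3R,3aS,4S,8aR)-3,4-dihydroxy-8a-methyl-3-(propan-2-yl)octahydroazulen-7(1H)-one; 16 (2E)-3-[4-(acetyloxy)phenyl]prop-2-enoic acid
Product: 17 (3R,3aS,4S,8aR)-3-hydroxy-8a-methyl-7-oxo-3-(propan-2-yl)decahydroazulen-4-yl (2E)-3-[4-(acetyloxy)phenyl]prop-2-enoate
Conditions: EDC·HCl, DMAP (cat.), CH2Cl2, 0 °C → rt
Reagents that add atoms: none
Why: Steglich esterification acylates the secondary C6 alcohol selectively, the hindered tertiary C4 alcohol being unreactive, and the E-alkene of the acid is retained.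

Step 12
Reactants: 17 (3R,3aS,4S,8aR)-3-hydroxy-8a-methyl-7-oxo-3-(propan-2-yl)decahydroazulen-4-yl (2E)-3-[4-(acetyloxy)phenyl]prop-2-enoate
Product: 18 (3R,3aS,4S,8aR)-3-hydroxy-8a-methyl-6-methylidene-7-oxo-3-(propan-2-yl)decahydroazulen-4-yl (2E)-3-[4-(acetyloxy)phenyl]prop-2-enoate
Conditions: (CH2O)n, i-Pr2NH·TFA (1 equiv), THF, reflux
Reagents that add atoms: formaldehyde (as paraformaldehyde), C=O
Why: Mannich-type α-methylenation through the ammonium salt/formaldehyde adduct should occur at C8, the only unhindered α-methylene of the C9 ketone (C10 is neopentyl to the quaternary C1), and elimination gives the exocyclic enone.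

Step 13
Reactants: 18 (3R,3aS,4S,8aR)-3-hydroxy-8a-methyl-6-methylidene-7-oxo-3-(propan-2-yl)decahydroazulen-4-yl (2E)-3-[4-(acetyloxy)phenyl]prop-2-enoate
Product: 19 (3R,3aS,4S,8aR)-3-hydroxy-6,8a-dimethyl-7-oxo-3-(propan-2-yl)-1,2,3,3a,4,7,8,8a-octahydroazulen-4-yl (2E)-3-[4-(acetyloxy)phenyl]prop-2-enoate
Conditions: RhCl3·3H2O (5 mol %), EtOH, 70 °C
Reagents that add atoms: none
Why: Rhodium hydride-mediated exo-to-endo alkene isomerisation moves the double bond to C7=C8, the only endocyclic conjugated position available and the more stable trisubstituted enone, which creates the C8 methyl group without touching a stereocentre.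

Step 14
Reactants: 19 (3R,3aS,4S,8aR)-3-hydroxy-6,8a-dimethyl-7-oxo-3-(propan-2-yl)-1,2,3,3a,4,7,8,8a-octahydroazulen-4-yl (2E)-3-[4-(acetyloxy)phenyl]prop-2-enoate
Product: 20 (3R,3aS,4S,8aR)-3-hydroxy-6,8a-dimethyl-7-oxo-3-(propan-2-yl)-1,2,3,3a,4,7,8,8a-octahydroazulen-4-yl (2E)-3-(4-hydroxyphenyl)prop-2-enoate (CNP0310968.1)
Conditions: NH4OAc, MeOH, rt
Reagents that add atoms: none
Why: Chemoselective transesterification (methanolysis) of the phenyl acetate, a far better acyl donor than the alkyl cinnamate, should release the phenol under near-neutral conditions that spare the γ-acyloxy enone.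

**Compound list**

1 | (S)-terpinen-4-ol, (1S)-4-methyl-1-(propan-2-yl)cyclohex-3-en-1-ol | CC1=CC[C@](O)(C(C)C)CC1 | starting material
2 | triethyl{[(1S)-4-methyl-1-(propan-2-yl)cyclohex-3-en-1-yl]oxy}silane | CC1=CC[C@](O[Si](CC)(CC)CC)(C(C)C)CC1 | intermediate
3 | (3S)-6-oxo-3-(propan-2-yl)-3-[(triethylsilyl)oxy]heptanal (keto aldehyde, not isolated) | CC(=O)CC[C@@](CC=O)(O[Si](CC)(CC)CC)C(C)C | intermediate
4 | (3S)-6-oxo-3-(propan-2-yl)-3-[(triethylsilyl)oxy]heptanoic acid | CC(=O)CC[C@@](CC(=O)O)(O[Si](CC)(CC)CC)C(C)C | intermediate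
5 | (3S)-6-methyl-3-(propan-2-yl)-3-[(triethylsilyl)oxy]hept-6-enoic acid | C=C(C)CC[C@@](CC(=O)O)(O[Si](CC)(CC)CC)C(C)C | intermediate
6 | (3-ethoxy-3-oxopropyl)zinc bromide | CCOC(=O)CC[Zn]Br | starting material
7 | (3S)-6-methyl-3-(propan-2-yl)-3-[(triethylsilyl)oxy]hept-6-enoyl chloride (acid chloride, not isolated) | C=C(C)CC[C@@](CC(=O)Cl)(O[Si](CC)(CC)CC)C(C)C | intermediate
8 | ethyl (6S)-9-methyl-4-oxo-6-(propan-2-yl)-6-[(triethylsilyl)oxy]dec-9-enoate | C=C(C)CC[C@@](CC(=O)CCC(=O)OCC)(O[Si](CC)(CC)CC)C(C)C | intermediate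
9 | ethyl (6S)-6-hydroxy-9-methyl-4-oxo-6-(propan-2-yl)dec-9-enoate | C=C(C)CC[C@@](CC(=O)CCC(=O)OCC)(O)C(C)C | intermediate
10 | 2-[(3R)-3-hydroxy-2,6-dimethylhept-6-en-3-yl]cyclopentane-1,3-dione (enol form) | C=C(C)CC[C@@](C1=C(O)CCC1=O)(O)C(C)C | intermediate
11 | 3-(benzyloxy)-2-[(3R)-3-hydroxy-2,6-dimethylhept-6-en-3-yl]cyclopent-2-en-1-one | C=C(C)CC[C@@](C1=C(OCc2ccccc2)CCC1=O)(O)C(C)C | intermediate
12 | (1R,5S,7R,10R)-5-(benzyloxy)-10-hydroxy-7-methyl-10-(propan-2-yl)tricyclo[5.3.0.0^{1,5}]decan-2-one | O=C1CC[C@]2(OCc3ccccc3)C[C@@]4(C)CC[C@@](O)(C(C)C)[C@@]124 | intermediate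
13 | (1S,5S,7R,10R)-5,10-dihydroxy-7-methyl-10-(propan-2-yl)tricyclo[5.3.0.0^{1,5}]decan-2-one (cyclobutanol, not isolated) | O=C1CC[C@]2(O)C[C@@]4(C)CC[C@@](O)(C(C)C)[C@@]124 | intermediate
14 | (3R,3aR,8aR)-3-hydroxy-8a-methyl-3-(propan-2-yl)octahydroazulene-4,7-dione | C1CC(=O)[C@@H]2[C@](C)(CC[C@@]2(O)C(C)C)CC1=O | intermediate
15 | (3R,3aS,4S,8aR)-3,4-dihydroxy-8a-methyl-3-(propan-2-yl)octahydroazulen-7(1H)-one | C1C[C@H](O)[C@@H]2[C@](C)(CC[C@@]2(O)C(C)C)CC1=O | intermediate
16 | (2E)-3-[4-(acetyloxy)phenyl]prop-2-enoic acid (4-acetoxycinnamic acid) | CC(=O)Oc1ccc(/C=C/C(O)=O)cc1 | starting material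
17 | (3R,3aS,4S,8aR)-3-hydroxy-8a-methyl-7-oxo-3-(propan-2-yl)decahydroazulen-4-yl (2E)-3-[4-(acetyloxy)phenyl]prop-2-enoate | C1C[C@H](OC(=O)/C=C/c3ccc(OC(C)=O)cc3)[C@@H]2[C@](C)(CC[C@@]2(O)C(C)C)CC1=O | intermediate
18 | (3R,3aS,4S,8aR)-3-hydroxy-8a-methyl-6-methylidene-7-oxo-3-(propan-2-yl)decahydroazulen-4-yl (2E)-3-[4-(acetyloxy)phenyl]prop-2-enoate | C=C1C[C@H](OC(=O)/C=C/c3ccc(OC(C)=O)cc3)[C@@H]2[C@](C)(CC[C@@]2(O)C(C)C)CC1=O | intermediate
19 | (3R,3aS,4S,8aR)-3-hydroxy-6,8a-dimethyl-7-oxo-3-(propan-2-yl)-1,2,3,3a,4,7,8,8a-octahydroazulen-4-yl (2E)-3-[4-(acetyloxy)phenyl]prop-2-enoate | CC1=C[C@H](OC(=O)/C=C/c3ccc(OC(C)=O)cc3)[C@@H]2[C@](C)(CC[C@@]2(O)C(C)C)CC1=O | intermediate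
20 | (3R,3aS,4S,8aR)-3-hydroxy-6,8a-dimethyl-7-oxo-3-(propan-2-yl)-1,2,3,3a,4,7,8,8a-octahydroazulen-4-yl (2E)-3-(4-hydroxyphenyl)prop-2-enoate | CC1=C[C@H](OC(=O)/C=C/c2ccc(O)cc2)[C@@H]2[C@](C)(CC[C@@]2(O)C(C)C)CC1=O | target

**Totals.** Total step count: 14. Longest linear sequence: 14 steps (1 → 20); compounds 6 and 16 are purchased.

**Steps most likely to fail**

1. Step 6 (dione formation). The ring closure is a 5-(enolendo) Claisen at the neopentyl carbon C5 and may be slow, so that retro-aldol cleavage of the β-hydroxy ketone during enolate equilibration, or intermolecular ester condensation, overtakes it. The fallback sets out from 9 and comes back at 10, and replaces the strong-base Claisen by a soft-enolisation C-acylation of an activated ester. Ester 9 is hydrolysed with pig liver esterase at pH 7 to the hydroxy keto acid F1. This is converted with pentafluorophenol and EDC·HCl into the pentafluorophenyl ester F2. F2 is cyclised with MgBr2·OEt2 and i-Pr2NEt in CH2Cl2 at rt, where magnesium chelation between the C4 hydroxyl and the ketone should direct enolisation to C5, to give 10.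

2. Step 8 (key photocycloaddition). The intramolecular hydrogen bond may be too weak to hold a single conformer, which would give poor discrimination of the two alkene faces and a mixture of C1 epimers. The fallback sets out from 11 and comes back at 12, and replaces the hydrogen bond by a covalent chelate. Treatment of 11 with Bu2BOTf and i-Pr2NEt in CH2Cl2 at −78 °C gives the dibutylboron chelate F3, in which boron bridges O4 and the C6 carbonyl oxygen in a six-membered ring and locks O4 syn to C6. Irradiation of this Lewis-acid-bound enone (λ > 300 nm, CH2Cl2, −40 °C) should give the boron-bound photoadduct F4, and mild aqueous work-up at pH 7 releases 12.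

3. Step 12 (α-methylenation, with the isomerisation of step 13). Regiocontrol between C8 and C10 may be incomplete, or over-methylenation and incomplete exo-to-endo migration may occur. The fallback sets out from 17 and comes back at 19, and builds the methyl enone by dehydrogenation and cross-coupling. IBX in DMSO/fluorobenzene at 70 °C dehydrogenates 17 to the enone F5; only C7=C8 can form because C1 is quaternary. Iodine and pyridine in CH2Cl2 then give the α-iodoenone F6 (α-iodination of the enone at C8). Stille coupling with Me4Sn (Pd2(dba)3, AsPh3, CuI, NMP, 50 °C) installs the C8 methyl group and gives 19.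

**Further compounds**

F1 | step 6 | (6S)-6-hydroxy-9-methyl-4-oxo-6-(propan-2-yl)dec-9-enoic acid | C=C(C)CC[C@@](CC(=O)CCC(=O)O)(O)C(C)C
F2 | step 6 | pentafluorophenyl (6S)-6-hydroxy-9-methyl-4-oxo-6-(propan-2-yl)dec-9-enoate | C=C(C)CC[C@@](CC(=O)CCC(=O)Oc1c(F)c(F)c(F)c(F)c1F)(O)C(C)C
F3 | step 8 | 3-(benzyloxy)-2-[(3R)-3-[(dibutylboranyl)oxy]-2,6-dimethylhept-6-en-3-yl]cyclopent-2-en-1-one (boron chelate) | C=C(C)CC[C@@](C1=C(OCc2ccccc2)CCC1=O)(OB(CCCC)CCCC)C(C)C
F4 | step 8 | (1R,5S,7R,10R)-5-(benzyloxy)-10-[(dibutylboranyl)oxy]-7-methyl-10-(propan-2-yl)tricyclo[5.3.0.0^{1,5}]decan-2-one | O=C1CC[C@]2(OCc3ccccc3)C[C@@]4(C)CC[C@@](OB(CCCC)CCCC)(C(C)C)[C@@]124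
F5 | step 12 | (3R,3aS,4S,8aR)-3-hydroxy-8a-methyl-7-oxo-3-(propan-2-yl)-1,2,3,3a,4,7,8,8a-octahydroazulen-4-yl (2E)-3-[4-(acetyloxy)phenyl]prop-2-enoate | C1=C[C@H](OC(=O)/C=C/c3ccc(OC(C)=O)cc3)[C@@H]2[C@](C)(CC[C@@]2(O)C(C)C)CC1=O
F6 | step 12 | (3R,3aS,4R,8aR)-3-hydroxy-6-iodo-8a-methyl-7-oxo-3-(propan-2-yl)-1,2,3,3a,4,7,8,8a-octahydroazulen-4-yl (2E)-3-[4-(acetyloxy)phenyl]prop-2-enoate | IC1=C[C@H](OC(=O)/C=C/c3ccc(OC(C)=O)cc3)[C@@H]2[C@](C)(CC[C@@]2(O)C(C)C)CC1=O
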